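**Assumptions:** The SMILES defines the (7R)-enantiomer (azaphilone numbering: C1, O2, C3, C4, C4a, C5–C8, C8a). The two acid chlorides are made in situ inside the coupling steps and are not numbered.

## Retrosynthetic overview

1. Target ⇐ one acid deprotection (t-Bu ester, two MOM ethers) of 15.
2. Pyran ring (formed last) ⇐ oxa-6π electrocyclisation and loss of Me2NH from the 1-oxatriene made by γ-acylation of the C4 methyl of 13 with fumaric half-ester chloride.
3. 13 ⇐ O-acylation of tertiary alcohol 8 with MOM-protected orsellinoyl chloride.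
4. Carbocycle (formed first) 8 ⇐ intramolecular C-acylation of dienamine 7 onto the dioxolanone C=O, releasing pivalaldehyde. C1 is placed on C8a before closure so the ring has no symmetric enol and C7 cannot racemise.
5. C7 ⇐ (S)-lactic acid via its cis pivalaldehyde acetal 3 and enolate C-acylation with retention (self-regeneration of the stereocentre).

## Route

**Step 1**
Reactants: 1 (S)-lactic acid; 2 pivalaldehyde
Product: 3 (2S,5S)-2-tert-butyl-5-methyl-1,3-dioxolan-4-one (cis)
Conditions: TsOH·H2O (cat.), H2SO4 (cat.), pentane, reflux, Dean–Stark; recrystallise from pentane, −78 °C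
Reagents that add atoms: pivalaldehyde, CC(C)(C)C=O
Why: Acid-catalysed acetalisation gives mainly the cis-dioxolanone (upgraded by crystallisation); the lactate centre sets the new acetal centre.

**Step 2**
Reactants: 3; 4 3-methylbut-2-enoyl chloride
Product: 5 (2S,5R)-2-tert-butyl-5-methyl-5-(3-methylbut-2-enoyl)-1,3-dioxolan-4-one
Conditions: LDA, THF, −78 °C; then cannulate into 4 (1.3 equiv), THF, −78 °C
Reagents that add atoms: 3-methylbut-2-enoyl chloride, CC(C)=CC(Cl)=O
Why: C-acylation of the lithium enolate anti to the t-Bu group puts the acyl group where H was (retention), setting the (R) quaternary carbon that becomes C7; the product has no α-H, so it cannot over-acylate.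

**Step 3**
Reactants: 5; 6 N,N-dimethylformamide dimethyl acetal (DMF-DMA)
Product: 7 (2S,5R)-2-tert-butyl-5-[(2Z,4E)-5-(dimethylamino)-3-methylpenta-2,4-dienoyl]-5-methyl-1,3-dioxolan-4-one (2E/2Z isomers interconvert)
Conditions: DMF-DMA (1.2 equiv), PhMe, 80 °C, N2 sweep to remove MeOH
Reagents that add atoms: DMF-DMA, COC(OC)N(C)C
Why: Vinylogous (γ) aminomethylenation of a β-methyl enone with no α′-H installs C1 on the future C8a before ring closure; the quaternary centre is untouched.

**Step 4**
Reactants: 7
Product: 8 (2R)-4-[(dimethylamino)methylidene]-2-hydroxy-2,5-dimethylcyclohex-5-ene-1,3-dione (ring A; pivalaldehyde lost)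
Conditions: PhMe, 100 °C, AcOH (5 mol %), pivalaldehyde distilled off
Reagents that add atoms: none
Why: Intramolecular enamine C-acylation (6-exo-trig, Dieckmann-type) by the activated acetal-lactone; the tetrahedral intermediate collapses to t-BuCHO and the tertiary alcohol, driven by vinylogous-amide formation. C7 stays quaternary and the ring is unsymmetrical, so there is no racemisation pathway.

**Step 5**
Reactants: 9 methyl orsellinate (methyl 2,4-dihydroxy-6-methylbenzoate); 10 chloromethyl methyl ether
Product: 11 methyl 2,4-bis(methoxymethoxy)-6-methylbenzoate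
Conditions: NaH, MOMCl, DMF, 0 °C → rt
Reagents that add atoms: MOMCl, COCCl
Why: Williamson O-alkylation of both phenoxides; MOM tolerates the later base steps and is removed by the final acid.

**Step 6**
Reactants: 11
Product: 12 2,4-bis(methoxymethoxy)-6-methylbenzoic acid
Conditions: KOH, MeOH/H2O, 75 °C; then citric acid to pH 4, 0 °C
Reagents that add atoms: hydroxide/water, [OH-].[K+] / O
Why: Saponification of the hindered methyl ester; MOM ethers are stable to base.

**Step 7**
Reactants: 8; 12
Product: 13 (1R)-3-[(dimethylamino)methylidene]-1,4-dimethyl-2,6-dioxocyclohex-4-en-1-yl 2,4-bis(methoxymethoxy)-6-methylbenzoate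
Conditions: 12, Ghosez's reagent (1-chloro-N,N,2-trimethylprop-1-en-1-amine), CH2Cl2, 0 °C → rt (acid chloride); 8, LiHMDS (1.05 equiv), THF, −78 °C; add acid chloride, −78 → 0 °C
Reagents that add atoms: 2,4-bis(methoxymethoxy)-6-methylbenzoyl chloride (from 12), COCOc1cc(C)c(C(Cl)=O)c(OCOC)c1
Why: O-acylation of the lithium tertiary alkoxide by a neutral-generated acid chloride; only the OH is deprotonated at this stoichiometry and C7 is not involved.

**Step 8 (key step)**
Reactants: 13; 14 (E)-4-tert-butoxy-4-oxobut-2-enoic acid (mono-tert-butyl fumarate)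
Product: 15 tert-butyl (2E)-3-[(7R)-7-{[2,4-bis(methoxymethoxy)-6-methylbenzoyl]oxy}-7-methyl-6,8-dioxo-7,8-dihydro-6H-isochromen-3-yl]prop-2-enoate
Conditions: 14, Ghosez's reagent, CH2Cl2, 0 °C (acid chloride); 13, LiHMDS (2.2 equiv), THF, −78 °C; add acid chloride, −78 → −20 °C; then AcOH (excess), 50 °C
Reagents that add atoms: tert-butyl (E)-4-chloro-4-oxobut-2-enoate (from 14), CC(C)(C)OC(=O)/C=C/C(Cl)=O
Why: Vinylogous Claisen (γ) acylation of the C4-methyl dienolate (α-attack would break the vinylogous-amide conjugation, as with lithiated 2-methyl-γ-pyrones) gives a keto-enaminone. Its (Z)-1-oxatriene tautomer (O=C3–C4=C4a–C8a=C1) undergoes thermal oxa-6π electrocyclisation to a 2-amino-2H-pyran, and E1cB loss of Me2NH (trapped by AcOH) gives the pyran ring; C7 is untouched.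

**Step 9**
Reactants: 15
Product: 16 mitorubrinic acid, (2E)-3-[(7R)-7-(2,4-dihydroxy-6-methylbenzoyloxy)-7-methyl-6,8-dioxo-7,8-dihydro-6H-isochromen-3-yl]prop-2-enoic acid
Conditions: TFA/CH2Cl2 (1:3), 1,3-dimethoxybenzene (cation scavenger), 0 °C → rt
Reagents that add atoms: none
Why: Acidolysis of the tert-butyl ester and both MOM acetals in one operation; the azaphilone core, the hindered tertiary benzoate and the E-alkene are acid-stable.

## Compound list

1 | (S)-lactic acid | C[C@H](O)C(=O)O | starting material
2 | pivalaldehyde | CC(C)(C)C=O | starting material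
3 | (2S,5S)-2-tert-butyl-5-methyl-1,3-dioxolan-4-one | C[C@@H]1O[C@H](C(C)(C)C)OC1=O | intermediate
4 | 3-methylbut-2-enoyl chloride | CC(C)=CC(Cl)=O | starting material
5 | (2S,5R)-2-tert-butyl-5-methyl-5-(3-methylbut-2-enoyl)-1,3-dioxolan-4-one | CC(C)=CC(=O)[C@@]1(C)O[C@H](C(C)(C)C)OC1=O | intermediate
6 | N,N-dimethylformamide dimethyl acetal | COC(OC)N(C)C | starting material
7 | (2S,5R)-2-tert-butyl-5-[(2Z,4E)-5-(dimethylamino)-3-methylpenta-2,4-dienoyl]-5-methyl-1,3-dioxolan-4-one | CN(C)/C=C/C(C)=C\C(=O)[C@@]1(C)O[C@H](C(C)(C)C)OC1=O | intermediate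
8 | (2R)-4-[(dimethylamino)methylidene]-2-hydroxy-2,5-dimethylcyclohex-5-ene-1,3-dione (enamine geometry not defined) | C[C@@]1(O)C(=O)C=C(C)C(=CN(C)C)C1=O | intermediate
9 | methyl orsellinate | COC(=O)c1c(C)cc(O)cc1O | starting material
10 | chloromethyl methyl ether | COCCl | starting material
11 | methyl 2,4-bis(methoxymethoxy)-6-methylbenzoate | COCOc1cc(C)c(C(=O)OC)c(OCOC)c1 | intermediate
12 | 2,4-bis(methoxymethoxy)-6-methylbenzoic acid | COCOc1cc(C)c(C(=O)O)c(OCOC)c1 | intermediate
13 | (1R)-3-[(dimethylamino)methylidene]-1,4-dimethyl-2,6-dioxocyclohex-4-en-1-yl 2,4-bis(methoxymethoxy)-6-methylbenzoate | COCOc1cc(C)c(C(=O)O[C@]2(C)C(=O)C=C(C)C(=CN(C)C)C2=O)c(OCOC)c1 | intermediate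
14 | (E)-4-tert-butoxy-4-oxobut-2-enoic acid | CC(C)(C)OC(=O)/C=C/C(=O)O | starting material
15 | tert-butyl ester, bis-MOM ether of mitorubrinic acid | COCOc1cc(C)c(C(=O)O[C@]2(C)C(=O)C=C3C=C(/C=C/C(=O)OC(C)(C)C)OC=C3C2=O)c(OCOC)c1 | intermediate
16 | mitorubrinic acid | Cc1cc(O)cc(O)c1C(=O)O[C@]1(C)C(=O)C=C2C=C(/C=C/C(=O)O)OC=C2C1=O | target

## Step count and risks

Total steps: 9. Longest linear sequence: 7 (steps 1–4, 7–9); steps 5–6 prepare the aryl acid.

Steps most likely to fail:

1. **Step 8** (γ- versus α-/O-acylation of the dienolate, then pyran closure). Fallback: condense 13 with N,N-dimethylacetamide dimethyl acetal to reach the 3-methyl azaphilone by the same electrocyclisation/elimination, then SeO2 to the 3-carbaldehyde and Wittig with Ph3P=CHCO2t-Bu.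
2. **Step 4** (neutral enamine acylation by the lactone; possible lactone methanolysis carried over from step 3). Fallback: hydrolyse the enamine of 7 to the 5-hydroxydienone and close ring A anionically (DBU, vinylogous Dieckmann through the doubly stabilised C8a enolate), then re-mask the formyl group with Me2NH.
3. **Step 7** (tertiary alkoxide with a di-ortho-substituted aroyl chloride). Fallback: acylate 8 by ketene trapping, generating the quinoketene from 7-(methoxymethoxy)-2,2,5-trimethyl-4H-1,3-benzodioxin-4-one (thermal or photochemical retro-[4+2]) in the presence of 8.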